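**Retrosynthetic overview**
- The aryl ketone comes from late oxidation of a benzylic alcohol; the methyl group next to the stereocentre comes from a CH2OH (tosylate, then hydride), which traces back to an acyl carbon.
- Key C–C bond (carbinol carbon to aryloxy-bearing carbon): auxiliary-controlled boron syn-aldol between an (R)-4-benzyl-N-(aryloxyacetyl)oxazolidinone and 3,4,5-trimethoxybenzaldehyde. This step fixes the carbon that ends as the (S) centre.
- The acyl oxazolidinone comes from the aryloxyacetic acid, made by O-alkylation of (E)-4-propenyl-2,6-dimethoxyphenol with ethyl bromoacetate; the phenol comes from 4-allyl-2,6-dimethoxyphenol by allyl-to-propenyl isomerisation.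
- No ring is formed: both benzene rings are bought intact, and the oxazolidinone ring of the auxiliary is bought and recovered.

Assumption: the stereocentre in the given SMILES is read as (S) and the propenyl group as (E).

**Route**

Step 1
Reactants: 1 4-allyl-2,6-dimethoxyphenol
Product: 2 (E)-2,6-dimethoxy-4-(prop-1-enyl)phenol
Conditions: RuHCl(CO)(PPh3)3 (2 mol%), toluene, 80 °C
Reagents that add atoms: none
Why: Ruthenium-hydride catalysed alkene isomerisation (hydrometalation/β-hydride elimination) moves the double bond into conjugation with the arene and gives the thermodynamically favoured E isomer (typically ≥95:5).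

Step 2
Reactants: 2 (E)-2,6-dimethoxy-4-(prop-1-enyl)phenol; 3 ethyl bromoacetate
Product: 4 ethyl 2-[2,6-dimethoxy-4-[(E)-prop-1-enyl]phenoxy]acetate
Conditions: K2CO3, acetone, reflux
Reagents that add atoms: none
Why: Williamson ether synthesis; the phenoxide displaces bromide from the activated α-bromo ester by SN2, and the mild base leaves the propenyl group untouched.

Step 3
Reactants: 4 ethyl 2-[2,6-dimethoxy-4-[(E)-prop-1-enyl]phenoxy]acetate
Product: 5 2-[2,6-dimethoxy-4-[(E)-prop-1-enyl]phenoxy]acetic acid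
Conditions: LiOH·H2O, THF/H2O, rt; then 1 M HCl to pH 3 at 0 °C; recrystallise (EtOAc/hexane)
Reagents that add atoms: lithium hydroxide LiOH, [Li+].[OH-]
Why: Ester saponification; brief cold acidification spares the acid-sensitive propenyl arene, and recrystallisation of the acid removes traces of the Z isomer.

Step 4
Reactants: 5 2-[2,6-dimethoxy-4-[(E)-prop-1-enyl]phenoxy]acetic acid; 6 pivaloyl chloride; 7 (R)-4-benzyloxazolidin-2-one
Product: 9 (R)-4-benzyl-3-[2-[2,6-dimethoxy-4-[(E)-prop-1-enyl]phenoxy]acetyl]oxazolidin-2-one, via mixed pivalic anhydride 8 (not isolated)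
Conditions: Et3N, THF, −20 °C; then LiCl, 7, −20 °C → rt
Reagents that add atoms: none
Why: N-acylation through a mixed anhydride; the LiCl-activated oxazolidinone attacks the less hindered aryloxyacetyl carbonyl, and the base-only conditions avoid HCl that could add to the propenyl group.

Step 5
Reactants: 9 (R)-4-benzyl-3-[2-[2,6-dimethoxy-4-[(E)-prop-1-enyl]phenoxy]acetyl]oxazolidin-2-one; 10 dibutylboron triflate; 11 3,4,5-trimethoxybenzaldehyde
Product: 14 (R)-4-benzyl-3-[(2R,3S)-2-[2,6-dimethoxy-4-[(E)-prop-1-enyl]phenoxy]-3-hydroxy-3-(3,4,5-trimethoxyphenyl)propanoyl]oxazolidin-2-one, via Z-boron enolate 12 (not isolated), via boron aldolate 13 (not isolated)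
Conditions: iPr2NEt, CH2Cl2, −78 → 0 °C; 11, −78 → 0 °C; pH 7 phosphate buffer, MeOH, 30% H2O2, 0 °C
Reagents that add atoms: none
Why: Evans syn-aldol reaction; the Z-boron enolate reacts through a closed Zimmerman–Traxler chair with the aldehyde approaching the face away from the benzyl group of the (R)-auxiliary, giving the syn (2R,3S) adduct whose C2 becomes the (S) centre of the target.

Step 6
Reactants: 14 (R)-4-benzyl-3-[(2R,3S)-2-[2,6-dimethoxy-4-[(E)-prop-1-enyl]phenoxy]-3-hydroxy-3-(3,4,5-trimethoxyphenyl)propanoyl]oxazolidin-2-one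
Product: 15 (R)-4-benzyl-3-[(2R,3S)-3-(tert-butyldimethylsilyloxy)-2-[2,6-dimethoxy-4-[(E)-prop-1-enyl]phenoxy]-3-(3,4,5-trimethoxyphenyl)propanoyl]oxazolidin-2-one
Conditions: TBSOTf, 2,6-lutidine, CH2Cl2, −78 → 0 °C
Reagents that add atoms: tert-butyldimethylsilyl triflate (TBSOTf), CC(C)(C)[Si](C)(C)OS(=O)(=O)C(F)(F)F
Why: Silyl ether protection of the secondary benzylic alcohol under buffered low-temperature conditions blocks retro-aldol and keeps this oxygen out of the later sulfonylation and hydride steps.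

Step 7
Reactants: 15 (R)-4-benzyl-3-[(2R,3S)-3-(tert-butyldimethylsilyloxy)-2-[2,6-dimethoxy-4-[(E)-prop-1-enyl]phenoxy]-3-(3,4,5-trimethoxyphenyl)propanoyl]oxazolidin-2-one
Product: 16 (2S,3S)-3-(tert-butyldimethylsilyloxy)-2-[2,6-dimethoxy-4-[(E)-prop-1-enyl]phenoxy]-3-(3,4,5-trimethoxyphenyl)propan-1-ol
Conditions: LiBH4, MeOH (1.5 equiv), THF, 0 °C
Reagents that add atoms: none
Why: Reductive cleavage of the N-acyl oxazolidinone at the exocyclic carbonyl gives the primary alcohol and returns the auxiliary; no bond at the stereocentres is touched (C2 changes from R to S only because the priority order changes).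

Step 8
Reactants: 16 (2S,3S)-3-(tert-butyldimethylsilyloxy)-2-[2,6-dimethoxy-4-[(E)-prop-1-enyl]phenoxy]-3-(3,4,5-trimethoxyphenyl)propan-1-ol
Product: 17 (2S,3S)-3-(tert-butyldimethylsilyloxy)-2-[2,6-dimethoxy-4-[(E)-prop-1-enyl]phenoxy]-3-(3,4,5-trimethoxyphenyl)propyl 4-methylbenzenesulfonate
Conditions: TsCl, Et3N, DMAP (cat.), CH2Cl2, 0 °C → rt
Reagents that add atoms: p-toluenesulfonyl chloride (TsCl), Cc1ccc(cc1)S(=O)(=O)Cl
Why: Sulfonylation of the only free (primary) hydroxyl turns it into a leaving group without affecting either stereocentre.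

Step 9
Reactants: 17 (2S,3S)-3-(tert-butyldimethylsilyloxy)-2-[2,6-dimethoxy-4-[(E)-prop-1-enyl]phenoxy]-3-(3,4,5-trimethoxyphenyl)propyl 4-methylbenzenesulfonate
Product: 18 tert-butyl-[(1S,2S)-2-[2,6-dimethoxy-4-[(E)-prop-1-enyl]phenoxy]-1-(3,4,5-trimethoxyphenyl)propoxy]dimethylsilane
Conditions: LiBHEt3, THF, 0 °C → rt
Reagents that add atoms: none
Why: SN2 hydride displacement of a primary tosylate by LiBHEt3, a hydride nucleophilic enough for β-branched sulfonates, converts CH2OTs into the methyl group while the silyl ether, aryl ethers and alkene are inert.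

Step 10
Reactants: 18 tert-butyl-[(1S,2S)-2-[2,6-dimethoxy-4-[(E)-prop-1-enyl]phenoxy]-1-(3,4,5-trimethoxyphenyl)propoxy]dimethylsilane
Product: 19 (1S,2S)-2-[2,6-dimethoxy-4-[(E)-prop-1-enyl]phenoxy]-1-(3,4,5-trimethoxyphenyl)propan-1-ol
Conditions: Bu4NF, THF, 0 °C → rt; H2O
Reagents that add atoms: none
Why: Fluoride-mediated desilylation driven by the strong Si–F bond frees the benzylic alcohol; the substrate has no base-sensitive position at this stage.

Step 11
Reactants: 19 (1S,2S)-2-[2,6-dimethoxy-4-[(E)-prop-1-enyl]phenoxy]-1-(3,4,5-trimethoxyphenyl)propan-1-ol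
Product: 20 (S)-2-[2,6-dimethoxy-4-[(E)-prop-1-enyl]phenoxy]-1-(3,4,5-trimethoxyphenyl)propan-1-one
Conditions: Dess–Martin periodinane, NaHCO3, CH2Cl2, 0 °C → rt
Reagents that add atoms: none
Why: Dess–Martin oxidation of the secondary benzylic alcohol under buffered, near-neutral conditions gives the aryl ketone without touching the alkene and without enolising the adjacent (S) centre.

**Compound list**
1 | 4-allyl-2,6-dimethoxyphenol | C=CCc1cc(OC)c(O)c(OC)c1 | starting material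
2 | (E)-2,6-dimethoxy-4-(prop-1-enyl)phenol | C/C=C/c1cc(OC)c(O)c(OC)c1 | intermediate
3 | ethyl bromoacetate | CCOC(=O)CBr | starting material
4 | ethyl 2-[2,6-dimethoxy-4-[(E)-prop-1-enyl]phenoxy]acetate | C/C=C/c1cc(OC)c(OCC(=O)OCC)c(OC)c1 | intermediate
5 | 2-[2,6-dimethoxy-4-[(E)-prop-1-enyl]phenoxy]acetic acid | C/C=C/c1cc(OC)c(OCC(=O)O)c(OC)c1 | intermediate
6 | pivaloyl chloride | CC(C)(C)C(=O)Cl | starting material
7 | (R)-4-benzyloxazolidin-2-one | O=C1N[C@H](Cc2ccccc2)CO1 | starting material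
8 | mixed anhydride of acid 5 with pivalic acid (not isolated) | C/C=C/c1cc(OC)c(OCC(=O)OC(=O)C(C)(C)C)c(OC)c1 | intermediate
9 | (R)-4-benzyl-3-[2-[2,6-dimethoxy-4-[(E)-prop-1-enyl]phenoxy]acetyl]oxazolidin-2-one | C/C=C/c1cc(OC)c(OCC(=O)N2[C@H](Cc3ccccc3)COC2=O)c(OC)c1 | intermediate
10 | dibutylboron triflate | CCCCB(CCCC)OS(=O)(=O)C(F)(F)F | starting material
11 | 3,4,5-trimethoxybenzaldehyde | COc1cc(C=O)cc(OC)c1OC | starting material
12 | (Z)-dibutylboron enolate of imide 9 (not isolated) | CCCCB(CCCC)O/C(=C\Oc1c(OC)cc(/C=C/C)cc1OC)N1[C@H](Cc2ccccc2)COC1=O | intermediate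
13 | dibutylboron aldolate of adduct 14 (not isolated) | C/C=C/c1cc(OC)c(O[C@@H](C(=O)N2[C@H](Cc3ccccc3)COC2=O)[C@@H](OB(CCCC)CCCC)c2cc(OC)c(OC)c(OC)c2)c(OC)c1 | intermediate
14 | (R)-4-benzyl-3-[(2R,3S)-2-[2,6-dimethoxy-4-[(E)-prop-1-enyl]phenoxy]-3-hydroxy-3-(3,4,5-trimethoxyphenyl)propanoyl]oxazolidin-2-one | C/C=C/c1cc(OC)c(O[C@@H](C(=O)N2[C@H](Cc3ccccc3)COC2=O)[C@@H](O)c2cc(OC)c(OC)c(OC)c2)c(OC)c1 | intermediate
15 | (R)-4-benzyl-3-[(2R,3S)-3-(tert-butyldimethylsilyloxy)-2-[2,6-dimethoxy-4-[(E)-prop-1-enyl]phenoxy]-3-(3,4,5-trimethoxyphenyl)propanoyl]oxazolidin-2-one | C/C=C/c1cc(OC)c(O[C@@H](C(=O)N2[C@H](Cc3ccccc3)COC2=O)[C@@H](O[Si](C)(C)C(C)(C)C)c2cc(OC)c(OC)c(OC)c2)c(OC)c1 | intermediate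
16 | (2S,3S)-3-(tert-butyldimethylsilyloxy)-2-[2,6-dimethoxy-4-[(E)-prop-1-enyl]phenoxy]-3-(3,4,5-trimethoxyphenyl)propan-1-ol | C/C=C/c1cc(OC)c(O[C@@H](CO)[C@@H](O[Si](C)(C)C(C)(C)C)c2cc(OC)c(OC)c(OC)c2)c(OC)c1 | intermediate
17 | (2S,3S)-3-(tert-butyldimethylsilyloxy)-2-[2,6-dimethoxy-4-[(E)-prop-1-enyl]phenoxy]-3-(3,4,5-trimethoxyphenyl)propyl 4-methylbenzenesulfonate | C/C=C/c1cc(OC)c(O[C@@H](COS(=O)(=O)c2ccc(C)cc2)[C@@H](O[Si](C)(C)C(C)(C)C)c2cc(OC)c(OC)c(OC)c2)c(OC)c1 | intermediate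
18 | tert-butyl-[(1S,2S)-2-[2,6-dimethoxy-4-[(E)-prop-1-enyl]phenoxy]-1-(3,4,5-trimethoxyphenyl)propoxy]dimethylsilane | C/C=C/c1cc(OC)c(O[C@@H](C)[C@@H](O[Si](C)(C)C(C)(C)C)c2cc(OC)c(OC)c(OC)c2)c(OC)c1 | intermediate
19 | (1S,2S)-2-[2,6-dimethoxy-4-[(E)-prop-1-enyl]phenoxy]-1-(3,4,5-trimethoxyphenyl)propan-1-ol | C/C=C/c1cc(OC)c(O[C@@H](C)[C@@H](O)c2cc(OC)c(OC)c(OC)c2)c(OC)c1 | intermediate
20 | (S)-2-[2,6-dimethoxy-4-[(E)-prop-1-enyl]phenoxy]-1-(3,4,5-trimethoxyphenyl)propan-1-one | C/C=C/c1cc(OC)c(O[C@@H](C)C(=O)c2cc(OC)c(OC)c(OC)c2)c(OC)c1 | target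

**Totals**
Total step count: 11. Longest linear sequence: 11 steps (1 → 20).

**Three steps most likely to fail, with fallbacks**

Step 5 (aldol). The bulky 2,6-dimethoxyaryloxy group may slow enolisation or lower the diastereoselectivity. The fallback takes the stereocentre from the chiral pool instead and sets out from phenol 2. Mitsunobu etherification with methyl (R)-lactate (PPh3, DIAD, THF, 0 °C → rt, inversion at carbon) gives methyl (S)-2-[2,6-dimethoxy-4-[(E)-prop-1-enyl]phenoxy]propanoate F1. Treatment with MeNH(OMe)·HCl and iPrMgCl (THF, −20 °C) converts it into the Weinreb amide (S)-2-[2,6-dimethoxy-4-[(E)-prop-1-enyl]phenoxy]-N-methoxy-N-methylpropanamide F2. Addition of commercial 3,4,5-trimethoxyphenylmagnesium bromide (THF, −10 °C, cold NH4Cl quench) gives the ketone directly, so the fallback comes back to the route at 20.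

Step 7 (reductive removal of the auxiliary). With the hindered α-aryloxy-β-silyloxy imide, hydride may attack the ring carbonyl and open the oxazolidinone. The fallback sets out from 15 and cleaves in two stages. LiOH/H2O2 (THF/H2O, 0 °C; Na2SO3 quench), which is selective for the exocyclic carbonyl, gives (2R,3S)-3-(tert-butyldimethylsilyloxy)-2-[2,6-dimethoxy-4-[(E)-prop-1-enyl]phenoxy]-3-(3,4,5-trimethoxyphenyl)propanoic acid F3. TMSCHN2 (MeOH/toluene, 0 °C) gives methyl (2R,3S)-3-(tert-butyldimethylsilyloxy)-2-[2,6-dimethoxy-4-[(E)-prop-1-enyl]phenoxy]-3-(3,4,5-trimethoxyphenyl)propanoate F4. Reduction of the ester with LiBH4 (THF, 0 °C → rt) comes back to the route at 16.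

Step 9 (hydride displacement of the tosylate). The primary carbon is β-branched and flanked by two bulky groups, so SN2 may be slow or give S–O cleavage back to 16. The fallback replaces the ionic displacement by a radical reduction and sets out from 16. PPh3, I2 and imidazole (CH2Cl2, rt) give tert-butyl-[(1S,2R)-2-[2,6-dimethoxy-4-[(E)-prop-1-enyl]phenoxy]-3-iodo-1-(3,4,5-trimethoxyphenyl)propoxy]dimethylsilane F5. Bu3SnH (2 equiv, about 0.5 M, to outrun β-scission of the aryloxy group) with AIBN in toluene at 80 °C removes the iodine and comes back to the route at 18.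

**Further compounds**
F1 | step 5 | methyl (S)-2-[2,6-dimethoxy-4-[(E)-prop-1-enyl]phenoxy]propanoate | C/C=C/c1cc(OC)c(O[C@@H](C)C(=O)OC)c(OC)c1
F2 | step 5 | (S)-2-[2,6-dimethoxy-4-[(E)-prop-1-enyl]phenoxy]-N-methoxy-N-methylpropanamide | C/C=C/c1cc(OC)c(O[C@@H](C)C(=O)N(C)OC)c(OC)c1
F3 | step 7 | (2R,3S)-3-(tert-butyldimethylsilyloxy)-2-[2,6-dimethoxy-4-[(E)-prop-1-enyl]phenoxy]-3-(3,4,5-trimethoxyphenyl)propanoic acid | C/C=C/c1cc(OC)c(O[C@@H](C(=O)O)[C@@H](O[Si](C)(C)C(C)(C)C)c2cc(OC)c(OC)c(OC)c2)c(OC)c1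
F4 | step 7 | methyl (2R,3S)-3-(tert-butyldimethylsilyloxy)-2-[2,6-dimethoxy-4-[(E)-prop-1-enyl]phenoxy]-3-(3,4,5-trimethoxyphenyl)propanoate | C/C=C/c1cc(OC)c(O[C@@H](C(=O)OC)[C@@H](O[Si](C)(C)C(C)(C)C)c2cc(OC)c(OC)c(OC)c2)c(OC)c1
F5 | step 9 | tert-butyl-[(1S,2R)-2-[2,6-dimethoxy-4-[(E)-prop-1-enyl]phenoxy]-3-iodo-1-(3,4,5-trimethoxyphenyl)propoxy]dimethylsilane | C/C=C/c1cc(OC)c(O[C@@H](CI)[C@@H](O[Si](C)(C)C(C)(C)C)c2cc(OC)c(OC)c(OC)c2)c(OC)c1
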